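(The runs are calculated for substances that don't exist, noise included.)

Picture a one-step world: substrate turns into target at a rate proportional to [substrate] and to the catalyst charged (pseudo-first-order), nothing is lost, and the logarithm of charged over remaining substrate grows in a straight line with time. Read these flasks against that zero.

the same everywhere: substrate 1.5 M

|  | coupling partner | free catalyst | temperature | remark | time |
|---|---|---|---|---|---|
| red | 3 M | 0.87 mM | 32 °C | run made earlier |  |
| ochre | 3 M | 2 mM | 49 °C | run made earlier |  |
| maple | 3.00 M | 1.3 mM |  | at 25 °C until 2.5 h, from then on at 55 °C | 5.0 h |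
| birch | 3.00 M | 1.3 mM |  | at 55 °C throughout | 1.2 h |

red run (percent of the substrate charged)

| time / h | target / % |
|---|---|
| 0.333 | 4.9 |
| 0.667 | 8.2 |
| 1.50 | 18.1 |
| 4.00 | 41.6 |

ochre run (percent of the substrate charged)

| time / min | target / % |
|---|---|
| 6.00 | 6.4 |
| 12.0 | 15.0 |
| 30.0 | 30.7 |
| 80.0 | 57.6 |

(readings scatter by 1 percentage point)

- the earlier runs were read with a standard deviation of 1 percentage point
- reactions considered so far: coupling partner + free catalyst <-> catalyst intermediate A; catalyst intermediate B -> free catalyst + target; coupling partner -> decomposition product; coupling partner + catalyst intermediate A -> spent catalyst; substrate + catalyst intermediate A -> catalyst intermediate B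

- which of the two ends with the higher amount of target, in percent of the substrate charged ("neither" if they lie within 2 percentage points) (maple / birch / neither)
- target at the end, in percent of the substrate charged, maple
- target at the end, in percent of the substrate charged, birch

First, how fast is that world at 1.3 mM of catalyst? The last reading of the red run, at 32 °C, scaled to that charge, gives 0.201 h⁻¹. Call this the exponent rate, the logarithm per hour at a stated catalyst charge and temperature.

So how does it move with temperature? The ochre reading at 30.0 min, scaled the same way, gives 0.477 h⁻¹ at 49 °C, so the readings double the exponent rate every 13.6 K. That makes 0.141 h⁻¹ at 25 °C and 0.647 h⁻¹ at 55 °C.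

But does the straight line hold when hot? The last ochre reading reaches 87.7% of the exponent its earlier rate promises, so I scale the hot time by that share. That reckons birch at 49.4%. The hot stage of maple lasts twice as long as birch, with the cold stage on top, so I reckon maple at 83.0%, higher than birch, though that hot stage of 2.50 h runs longer than the 80.0 min of the last ochre reading.

The forecast also names maple, with 73% (63% to 83%) for maple, below my figure, and 47% (40% to 55%) for birch, noting of the ochre run: “It then sags, suggesting catalyst decay”.

The flask gives maple: maple 78.7%, birch 49.2%.

    coupling partner + free catalyst ⇌ catalyst intermediate A (K = 0.0550 M⁻¹, k = 0.0630 M⁻¹ s⁻¹, Ea = 54.0 kJ mol⁻¹, ΔH = −10.0 kJ mol⁻¹)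
    catalyst intermediate B → free catalyst + target (k = 0.160 s⁻¹, Ea = 75.0 kJ mol⁻¹)
    coupling partner → decomposition product (k = 8.70 × 10⁻⁸ s⁻¹, Ea = 114 kJ mol⁻¹)
    coupling partner + catalyst intermediate A → spent catalyst (k = 8.10 × 10⁻⁶ M⁻¹ s⁻¹, Ea = 70.0 kJ mol⁻¹)
    substrate + catalyst intermediate A → catalyst intermediate B (k = 0.410 M⁻¹ s⁻¹, Ea = 39.0 kJ mol⁻¹)
    (constants at 25 °C)

Against the one-step 0.647 h⁻¹, birch averaged 0.564 h⁻¹, and the hot stage of maple averaged less still, 0.481 h⁻¹. Carried without any sag to a flask charged like birch but run at 40 °C, the exponent rate is 0.302 h⁻¹, which reckons 30.4% of target after 1.2 h, and that flask gives 31.2%.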